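## Structural features

The target is a biflavone: two 5,7-dihydroxy-2-arylchromen-4-one units joined by one aryl–aryl bond from C6 of unit 1 (2-aryl = 4-methoxyphenyl) to C8 of unit 2 (2-aryl = 4-hydroxyphenyl). The connecting bond has four ortho substituents (5-OH and 7-OH of unit 1, 7-OH and the O1-bearing C8a of unit 2), so it is a crowded axis. There is no stereocentre, and the SMILES string fixes no configuration at the axis. Five phenols must be free at the end while one aryl methyl ether stays, which excludes a global demethylation as the last step. The fragile parts are the two pyranones, which open in hot alkali and can reclose through the other peri oxygen when a 5-hydroxyl is free (Wessely–Moser pathway), and the electron-rich phloroglucinol rings, which take up electrophiles at any free carbon. The real difficulty is regiochemical: each phloroglucinol-derived ring must close its pyranone through one particular oxygen. Unit 1 is easy, because a 4-hydroxy-2,6-dioxygenated aryl group is symmetric about the biaryl axis and both carbons ortho to the hydroxyl are equivalent. Unit 2 is hard, because its pyranone must use the crowded oxygen on C8a, next to the biaryl carbon C8. The key step exploits the fact that this oxygen lies between C4a and C8: once it alone carries the 4-(benzyloxy)benzoyl group and C4 carries a phosphorus ylide at the future C3, joining C3 to the ester carbon (future C2) can only give the 8-linked flavone.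

## Logic of the disconnections

24 to 23: the five benzylic C–O bonds are cut. Benzyl is chosen because it can be removed by hydrogenolysis without touching the methyl ether, so the one O-methyl group is distinguished from the five other oxygens from the first step on. The demand on the forward step is that hydrogenolysis stops before the C2=C3 bonds of the two flavones are reduced.

23 to 22: the C4–C4a bond of unit 1 is cut (intramolecular acylation of an arene by a carboxylic acid). In 22 the aryloxy ring is symmetric about the biaryl axis, so acylation at either ortho carbon gives the same 6-linked unit. One ring is removed and no regiochemical question remains. The forward step needs the carboxyl cis to the aryloxy group (or able to become so) and an activation mild enough for five benzyl ethers.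

22 to 21, then to 18 and 20 (20 from 19): the ester is returned, then the O1–C2 bond of unit 1 (aryl oxygen to vinyl carbon) is cut as a conjugate addition of a phenol to an ynoate. This is convergent: the whole C2–C3–C4 chain with its 4-methoxyphenyl group arrives in one piece, and 18 has only one free phenol. The forward steps require the pyranone of unit 2 to survive carbonate and then hydroxide at moderate temperature.

18 to 17: the O–Si bond is cut. The silyl group marks the one oxygen that becomes O1 of unit 1 and is orthogonal to benzyl. Buffered fluoride is needed so that the flavone does not meet a strongly basic phenoxide.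

17 to 16 (key disconnection): the C2=C3 bond of the unit 2 pyranone is cut to an aryl ester and a keto-stabilized ylide. The crowded O1–C2 bond already exists in 16 as an ester, so the ring is closed at carbon under neutral conditions, at the flavone oxidation level and without acid. A check of the atom mapping shows that the structures of 16 and 17 are consistent: in 16 the aroyloxy carbon lies between the acyl carbon and the biaryl carbon (future C8a between C4a and C8), and the silyloxy group para to the biaryl bond becomes O1 of unit 1. No correction of these structures is needed. The forward step must favour olefination of the ester over transfer of the aroyl group to the ylide carbon.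

16 to 14 and 15, then 14 to 12 to 9: the ester C–O bond, the C–P bond and the C–Br bond are cut in turn. Because 14 has a single hydroxyl, acylation fixes O1 without ambiguity. The demands are O-acylation of a crowded phenol in preference to C-acylation of the ylide, and side-chain bromination of 9 without bromination of three electron-rich rings. The second demand is met by brominating the silyl enol ether (via 10 and 11) instead of the ketone. Thermolysis is kept as a separate operation after the acylation, with salts washed out.

9 to 3 and 8: the biaryl bond is cut (cross-coupling of an aryl iodide with an arylboronate). This divides the molecule into two phloroglucinol pieces of similar size, each available in two or three steps. The forward step must form a tetra-ortho-substituted biaryl before the boronate is lost by protodeboronation.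

3 to 2 to 1, and 8 to 6 to 5 to 4: carbon–iodine, carbon–boron, carbon–bromine and oxygen–protecting-group bonds are cut back to the commercial compounds 1 and 4. The demands are regiochemical: iodine must go ortho to the chelated phenol of 2, and bromine in 5 must go between the two benzyloxy groups, for which the bulky silyl group is relied on.

## Other disconnections considered

Alternative 1: The cut is the O1–C2 bond of unit 1, made by isomerization instead of direct bond formation. The precursor would be the 8,8''-linked biflavone A1, in which unit 1 is present as its 8-aryl-5,7-dihydroxy isomer and unit 2 carries a 5-methoxy group as a lock. Hot aqueous acid would open the unit 1 pyranone to the 1,3-diketone and let it reclose through the former 5-hydroxyl to give the 6,8''-linked A2, the 5-O-methyl ether (at unit 2) of the target. Selective cleavage of the chelated 5-methoxy group would finish the synthesis.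
- In its favour: the biaryl bond of A1 joins two carbons of the same kind (each ortho to the phenol of a phloroacetophenone), so both halves could come from one halogenated acetophenone. No benzyl groups are needed. On step economy this plan is probably the better one.
- Against it here: the Wessely–Moser process is an equilibration. An aryl group between a hydroxyl and the ring oxygen (8-position) or between two hydroxyls (6-position) has no strong thermodynamic bias, so a mixture of A1 and A2 that is hard to separate must be expected. The hot acid also endangers the 4'-methyl ether. The lock and the final 5-O-demethylation next to a second methyl ether use up part of the saving.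
- Comparison: both plans rest on the same structural fact, that O1 and the 5-oxygen are interchangeable partners of the acyl group on C4a. The chosen plan decides between them by construction under kinetic control; alternative 1 leaves the decision to an equilibrium. It is shorter but less certain.

Alternative 2: The cut is C4–C4a of unit 1. The (Z)-3-aryloxy-3-(4-methoxyphenyl)acrylic acid (compound 22 of the route) is activated as a mixed anhydride and acylates the ortho carbon of its symmetric aryloxy ring to give A3, the penta-O-benzyl ether of the target, identical with 23. This is not a rival route: it is the closure that the chosen plan uses for unit 1 in step 15, and the only question is which ring closure carries the strategy.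
- In its favour: it is regiochemically unambiguous by symmetry, electronically well matched (acylation of a phloroglucinol-type ring), and convergent. In step count it equals the chosen plan, since the sequences coincide. As a ring closure it is mechanistically simpler and more certain than the ester Wittig step, and on that point it is the better of the two.
- Against it as the central idea: it solves the easy half of the problem and says nothing about how the unit 2 pyranone is attached through the crowded oxygen. The same closure applied to unit 2 would need conjugate addition of the hindered phenol next to the biaryl carbon, which is less attractive than acylating that phenol. A conventional base-induced acyl shift and acid cyclodehydration for unit 2 would expose the silyl marker and the benzyl ethers to acid twice.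
- Comparison: the two disconnections complement each other, and the plan adopted uses both.

Alternative 3: The cut is C5–C6 of the benzo ring of unit 2. The precursor would be the pyranone keto ester A4. Excess LiN(SiMe3)2 would form its dienolate, whose methyl ketone terminus (future C6) attacks the ester carbon (future C5) in a Claisen-type 6-exo-trig closure. Aromatization would give A5, the 5,7-dihydroxy analogue of 17.
- In its favour: the benzo ring is built with the aryl group already on the future C8, so the regiochemical certainty equals that of the chosen plan. No bond has to be made at the crowded oxygen. Two phenols appear without protecting groups.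
- Against it here: A4 is no simpler than 16. It is a trisubstituted 4-pyranone with a doubly activated benzylic methine attached to a di-ortho-substituted aryl group, and its assembly would take at least as many steps as the path from 3 to 16. Excess strong base meets an electrophilic pyranone and an aryl silyl ether. The free 5- and 7-hydroxyls of A5 are a liability afterwards: the acidic 7-hydroxyl would compete in the oxa-Michael step, and a free 5-hydroxyl reopens the Wessely–Moser pathway for unit 2 in the acid step, so A5 would have to be benzylated to reach 17.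
- Comparison: on structure and mechanism it is sound and equal in regiocontrol; on step economy it is the weaker plan.

Key step: step 10

Remark: the target SMILES defines no configuration at the hindered biaryl axis, so the route is planned for the racemate with respect to that axis (the axis becomes stereogenic only in step 15).
Remark: compounds 21 and 22 are drawn as the (Z)-isomers expected from anti addition; any (E)-isomer is carried along, since the acidic closure conditions should equilibrate the two.
Abbreviations used in the step names: Ar = 2,6-bis(benzyloxy)-4-[tri(propan-2-yl)silyloxy]phenyl; Fl = 5,7-bis(benzyloxy)-2-[4-(benzyloxy)phenyl]-4-oxo-4H-chromen-8-yl. Full names are in the compound list.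

Step 1
Reactants: 1 2,4,6-trihydroxyacetophenone
Product: 2 1-[2,4-bis(benzyloxy)-6-hydroxyphenyl]ethan-1-one
Conditions: BnBr (2.05 equiv), K2CO3, DMF, rt
Reagents that add atoms: benzyl bromide, BrCc1ccccc1
Why: Williamson etherification; the hydroxyl hydrogen-bonded to the acetyl carbonyl is the least nucleophilic, so two equivalents of bromide should alkylate the other two oxygens and leave the chelated phenol free.

Step 2
Reactants: 2 1-[2,4-bis(benzyloxy)-6-hydroxyphenyl]ethan-1-one
Product: 3 1-[4,6-bis(benzyloxy)-2-hydroxy-3-iodophenyl]ethan-1-one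
Conditions: BnMe3N·ICl2, NaHCO3, CH2Cl2–MeOH, rt
Reagents that add atoms: benzyltrimethylammonium dichloroiodate, C[N+](C)(C)Cc1ccccc1.Cl[I-]Cl
Why: Electrophilic aromatic iodination; the free chelated phenol is the strongest ortho director, so iodine should enter at C3 (the future C8 of unit 2), and the buffered mild reagent should avoid di-iodination and ether cleavage.

Step 3
Reactants: 4 3,5-bis(benzyloxy)phenol
Product: 5 [3,5-bis(benzyloxy)phenoxy]tri(propan-2-yl)silane
Conditions: i-Pr3SiCl, imidazole, DMF, rt
Reagents that add atoms: chlorotri(propan-2-yl)silane, CC(C)[Si](Cl)(C(C)C)C(C)C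
Why: Silylation of a phenol; the triisopropylsilyl ether marks the future O1 of unit 1, is orthogonal to benzyl, and should survive organolithium, cross-coupling and thermolysis conditions.

Step 4
Reactants: 5 [3,5-bis(benzyloxy)phenoxy]tri(propan-2-yl)silane
Product: 6 [4-bromo-3,5-bis(benzyloxy)phenoxy]tri(propan-2-yl)silane
Conditions: NBS (1.0 equiv), MeCN, −20 → 0 °C
Reagents that add atoms: N-bromosuccinimide, O=C1CCC(=O)N1Br
Why: Electrophilic aromatic bromination; all three free carbons are activated by the three oxygens, and the bulky silyl group should shield its two neighbours, so one bromine is expected at the carbon between the benzyloxy groups, para to the silyloxy group.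

Step 5
Reactants: 6 [4-bromo-3,5-bis(benzyloxy)phenoxy]tri(propan-2-yl)silane
Product: 8 2-(Ar)-4,4,5,5-tetramethyl-1,3,2-dioxaborolane, via aryllithium 7 (not isolated)
Conditions: n-BuLi, THF, −78 °C; i-PrOBpin, −78 °C → rt; H2O
Reagents that add atoms: n-butyllithium (lithium of 7), [Li]CCCC; 2-isopropoxy-4,4,5,5-tetramethyl-1,3,2-dioxaborolane, CC(C)OB1OC(C)(C)C(C)(C)O1
Why: Bromine–lithium exchange at −78 °C is faster than benzylic deprotonation; the aryllithium is para to the silyloxy group, so no silyl shift to carbon is possible, and the borate ester should trap it as the pinacol boronate.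

Step 6
Reactants: 3 1-[4,6-bis(benzyloxy)-2-hydroxy-3-iodophenyl]ethan-1-one; 8 2-(Ar)-4,4,5,5-tetramethyl-1,3,2-dioxaborolane
Product: 9 1-[4,6-bis(benzyloxy)-3-(Ar)-2-hydroxyphenyl]ethan-1-one
Conditions: Pd(OAc)2 (5 mol %), SPhos (2-dicyclohexylphosphino-2',6'-dimethoxybiphenyl, 10 mol %), K3PO4, toluene–H2O, 90 °C; 8 in excess
Reagents that add atoms: none
Why: Suzuki–Miyaura coupling; the dialkylbiarylphosphine ligand is suited to tetra-ortho-substituted biaryls, the aryl iodide adds readily to zerovalent palladium, and the chelated phenol and the silyl ether should tolerate aqueous phosphate.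

Step 7
Reactants: 9 1-[4,6-bis(benzyloxy)-3-(Ar)-2-hydroxyphenyl]ethan-1-one
Product: 12 2-bromo-1-[4,6-bis(benzyloxy)-3-(Ar)-2-hydroxyphenyl]ethan-1-one, via bis(trimethylsilyl) enol ether 10 (not isolated), via O-trimethylsilyl bromoketone 11 (not isolated)
Conditions: LiN(SiMe3)2 (2.2 equiv), Me3SiCl, THF, −78 → 0 °C; NBS, −78 °C; 1 M HCl, THF, 0 °C
Reagents that add atoms: chlorotrimethylsilane (silyl groups of 10 and 11), C[Si](C)(C)Cl; N-bromosuccinimide, O=C1CCC(=O)N1Br
Why: α-Bromination through the silyl enol ether; double deprotonation and silylation masks the phenol and turns the methyl ketone into an enol ether that should react with NBS at −78 °C far faster than the electron-rich rings, and the brief acidic work-up frees the phenol without a base that could close a benzofuranone.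

Step 8
Reactants: 12 2-bromo-1-[4,6-bis(benzyloxy)-3-(Ar)-2-hydroxyphenyl]ethan-1-one
Product: 14 1-[4,6-bis(benzyloxy)-3-(Ar)-2-hydroxyphenyl]-2-(triphenyl-λ5-phosphanylidene)ethan-1-one, via phosphonium bromide 13 (not isolated)
Conditions: PPh3, toluene, rt → 50 °C; then aq. Na2CO3, CH2Cl2, rt
Reagents that add atoms: triphenylphosphine, c1ccc(cc1)P(c1ccccc1)c1ccccc1
Why: SN2 displacement of the primary α-bromide by the phosphine gives the phenacylphosphonium salt, and carbonate removes its acidic α-proton to give the keto-stabilized ylide, which is stable to water and keeps its phenol free.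

Step 9
Reactants: 14 1-[4,6-bis(benzyloxy)-3-(Ar)-2-hydroxyphenyl]-2-(triphenyl-λ5-phosphanylidene)ethan-1-one; 15 4-(benzyloxy)benzoyl chloride
Product: 16 3,5-bis(benzyloxy)-6-(Ar)-2-[(triphenyl-λ5-phosphanylidene)acetyl]phenyl 4-(benzyloxy)benzoate
Conditions: pyridine, CH2Cl2, 0 °C → rt; aqueous wash to remove pyridinium chloride
Reagents that add atoms: none
Why: Acylation of a phenol by an acid chloride; in pyridine the phenolic oxygen of such hydroxy ylides is acylated in preference to the conjugated, sterically shielded ylide carbon, and since 14 has only this hydroxyl the aroyl group is fixed on the oxygen that becomes O1.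

Step 10
Reactants: 16 3,5-bis(benzyloxy)-6-(Ar)-2-[(triphenyl-λ5-phosphanylidene)acetyl]phenyl 4-(benzyloxy)benzoate
Product: 17 5,7-bis(benzyloxy)-8-(Ar)-2-[4-(benzyloxy)phenyl]-4H-chromen-4-one
Conditions: toluene, 110 °C, N2
Reagents that add atoms: none
Why: This is an intramolecular Wittig olefination of an aryl ester, the reaction type known for making chromones and flavones from 2-acyloxyphenacylidene phosphoranes. The ylide carbon (future C3) adds to the carbonyl carbon of the neighbouring aroyloxy group (future C2); the ring formed holds C3, C4, C4a, C8a, O1 and C2 with the attacked C=O outside it, a 6-exo-trig closure. The zwitterionic adduct closes to a 1,2-oxaphosphetane, whose cycloreversion releases triphenylphosphine oxide and the C2=C3 double bond, so the pyranone arrives at the flavone oxidation level without dehydrogenation or acid. No stereocentre is formed, and the new double bond is endocyclic, so no E/Z question arises. The selectivity needed is olefination over collapse of the adduct with loss of the phenoxide (an O-to-C aroyl shift); the fixed ortho arrangement holds ylide and ester in the geometry for oxaphosphetane formation, and neutral salt-free conditions offer no base or nucleophile to shuttle the acyl group. Regiochemistry is not at stake here: O1 was defined when the only phenol of 14 was acylated, and with the 5-oxygen benzylated the ring cannot open and reclose to the 6-linked isomer. The silyl ether and the benzyl ethers should be inert in hot toluene.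

Step 11
Reactants: 17 5,7-bis(benzyloxy)-8-(Ar)-2-[4-(benzyloxy)phenyl]-4H-chromen-4-one
Product: 18 5,7-bis(benzyloxy)-8-[2,6-bis(benzyloxy)-4-hydroxyphenyl]-2-[4-(benzyloxy)phenyl]-4H-chromen-4-one
Conditions: Bu4NF, AcOH, THF, 0 °C
Reagents that add atoms: none
Why: Fluoride-induced cleavage of the aryl silyl ether; acetic acid buffers the phenoxide so that the flavone is not exposed to strong base, benzyl ethers are untouched, and the phenol obtained is symmetric about the biaryl axis.

Step 12
Reactants: 19 3-(4-methoxyphenyl)prop-2-ynoic acid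
Product: 20 ethyl 3-(4-methoxyphenyl)prop-2-ynoate
Conditions: EtI, K2CO3, DMF, rt
Reagents that add atoms: iodoethane, CCI
Why: O-Alkylation of the carboxylate under mild base gives the ynoate without heating the acid, which avoids decarboxylation or hydration of the arylpropiolic acid.

Step 13
Reactants: 18 5,7-bis(benzyloxy)-8-[2,6-bis(benzyloxy)-4-hydroxyphenyl]-2-[4-(benzyloxy)phenyl]-4H-chromen-4-one; 20 ethyl 3-(4-methoxyphenyl)prop-2-ynoate
Product: 21 ethyl (2Z)-3-[3,5-bis(benzyloxy)-4-(Fl)phenoxy]-3-(4-methoxyphenyl)prop-2-enoate
Conditions: K2CO3 (0.5 equiv), DMF, 70 °C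
Reagents that add atoms: none
Why: Oxa-Michael addition of the only phenoxide to the β-carbon of the ynoate; the phenol has two ortho hydrogens and is a good nucleophile, anti addition across the triple bond should place the aryloxy group cis to the ester (Z), and the flavone and benzyl ethers tolerate carbonate in DMF.

Step 14
Reactants: 21 ethyl (2Z)-3-[3,5-bis(benzyloxy)-4-(Fl)phenoxy]-3-(4-methoxyphenyl)prop-2-enoate
Product: 22 (2Z)-3-[3,5-bis(benzyloxy)-4-(Fl)phenoxy]-3-(4-methoxyphenyl)prop-2-enoic acid
Conditions: LiOH, THF–MeOH–H2O, rt → 40 °C; then 1 M HCl to pH 3, 0 °C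
Reagents that add atoms: lithium hydroxide (hydroxyl oxygen of the acid), [Li+].[OH-]
Why: Saponification of the ethyl ester near room temperature, where the flavone ring and the aryl vinyl ether should stay intact; cold acidification to pH 3 liberates the acid without hydrolysing the enol ether.

Step 15
Reactants: 22 (2Z)-3-[3,5-bis(benzyloxy)-4-(Fl)phenoxy]-3-(4-methoxyphenyl)prop-2-enoic acid
Product: 23 5,7-bis(benzyloxy)-6-(Fl)-2-(4-methoxyphenyl)-4H-chromen-4-one
Conditions: (CF3CO)2O, CH2Cl2, 0 °C → rt
Reagents that add atoms: none
Why: Intramolecular Friedel–Crafts acylation via the mixed trifluoroacetic anhydride; the acyl carbon (future C4) attacks the carbon ortho to the aryloxy oxygen (future C4a) of a ring activated by three oxygens, both ortho carbons are equivalent so only the 6-linked unit 1 can form, and the trifluoroacetic acid released can equilibrate any (E)-acid through the aryloxy- and anisyl-stabilized cation; the biaryl axis becomes stereogenic here and forms as the racemate.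

Step 16
Reactants: 23 5,7-bis(benzyloxy)-6-(Fl)-2-(4-methoxyphenyl)-4H-chromen-4-one
Product: 24 5,7-dihydroxy-6-[5,7-dihydroxy-2-(4-hydroxyphenyl)-4-oxo-4H-chromen-8-yl]-2-(4-methoxyphenyl)-4H-chromen-4-one
Conditions: H2 (1 atm), Pd/C, THF–MeOH, rt
Reagents that add atoms: none
Why: Hydrogenolysis of five aryl benzyl ethers over palladium; the aryl methyl ether is inert, and the conjugated C2=C3 bonds of flavones are reduced much more slowly than benzyl ethers are cleaved, so the reaction is stopped once the benzyl groups are gone.

Compound list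

1 | 2,4,6-trihydroxyacetophenone | CC(=O)c1c(O)cc(O)cc1O | starting material
2 | 1-[2,4-bis(benzyloxy)-6-hydroxyphenyl]ethan-1-one | CC(=O)c1c(O)cc(OCc2ccccc2)cc1OCc1ccccc1 | intermediate
3 | 1-[4,6-bis(benzyloxy)-2-hydroxy-3-iodophenyl]ethan-1-one | CC(=O)c1c(O)c(I)c(OCc2ccccc2)cc1OCc1ccccc1 | intermediate
4 | 3,5-bis(benzyloxy)phenol | Oc1cc(OCc2ccccc2)cc(OCc2ccccc2)c1 | starting material
5 | [3,5-bis(benzyloxy)phenoxy]tri(propan-2-yl)silane | CC(C)[Si](Oc1cc(OCc2ccccc2)cc(OCc2ccccc2)c1)(C(C)C)C(C)C | intermediate
6 | [4-bromo-3,5-bis(benzyloxy)phenoxy]tri(propan-2-yl)silane | CC(C)[Si](Oc1cc(OCc2ccccc2)c(Br)c(OCc2ccccc2)c1)(C(C)C)C(C)C | intermediate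
7 | {2,6-bis(benzyloxy)-4-[tri(propan-2-yl)silyloxy]phenyl}lithium | [Li]c1c(OCc2ccccc2)cc(O[Si](C(C)C)(C(C)C)C(C)C)cc1OCc1ccccc1 | intermediate
8 | 2-{2,6-bis(benzyloxy)-4-[tri(propan-2-yl)silyloxy]phenyl}-4,4,5,5-tetramethyl-1,3,2-dioxaborolane | CC1(C)OB(OC1(C)C)c1c(OCc2ccccc2)cc(O[Si](C(C)C)(C(C)C)C(C)C)cc1OCc1ccccc1 | intermediate
9 | 1-(4,6-bis(benzyloxy)-3-{2,6-bis(benzyloxy)-4-[tri(propan-2-yl)silyloxy]phenyl}-2-hydroxyphenyl)ethan-1-one | CC(=O)c1c(O)c(-c2c(OCc3ccccc3)cc(O[Si](C(C)C)(C(C)C)C(C)C)cc2OCc2ccccc2)c(OCc2ccccc2)cc1OCc1ccccc1 | intermediate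
10 | {[1-(4,6-bis(benzyloxy)-3-{2,6-bis(benzyloxy)-4-[tri(propan-2-yl)silyloxy]phenyl}-2-(trimethylsilyloxy)phenyl)ethenyl]oxy}trimethylsilane | C=C(O[Si](C)(C)C)c1c(O[Si](C)(C)C)c(-c2c(OCc3ccccc3)cc(O[Si](C(C)C)(C(C)C)C(C)C)cc2OCc2ccccc2)c(OCc2ccccc2)cc1OCc1ccccc1 | intermediate
11 | 2-bromo-1-(4,6-bis(benzyloxy)-3-{2,6-bis(benzyloxy)-4-[tri(propan-2-yl)silyloxy]phenyl}-2-(trimethylsilyloxy)phenyl)ethan-1-one | O=C(CBr)c1c(O[Si](C)(C)C)c(-c2c(OCc3ccccc3)cc(O[Si](C(C)C)(C(C)C)C(C)C)cc2OCc2ccccc2)c(OCc2ccccc2)cc1OCc1ccccc1 | intermediate
12 | 2-bromo-1-(4,6-bis(benzyloxy)-3-{2,6-bis(benzyloxy)-4-[tri(propan-2-yl)silyloxy]phenyl}-2-hydroxyphenyl)ethan-1-one | O=C(CBr)c1c(O)c(-c2c(OCc3ccccc3)cc(O[Si](C(C)C)(C(C)C)C(C)C)cc2OCc2ccccc2)c(OCc2ccccc2)cc1OCc1ccccc1 | intermediate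
13 | [2-(4,6-bis(benzyloxy)-3-{2,6-bis(benzyloxy)-4-[tri(propan-2-yl)silyloxy]phenyl}-2-hydroxyphenyl)-2-oxoethyl]triphenylphosphonium bromide | [Br-].O=C(C[P+](c1ccccc1)(c1ccccc1)c1ccccc1)c1c(O)c(-c2c(OCc3ccccc3)cc(O[Si](C(C)C)(C(C)C)C(C)C)cc2OCc2ccccc2)c(OCc2ccccc2)cc1OCc1ccccc1 | intermediate
14 | 1-(4,6-bis(benzyloxy)-3-{2,6-bis(benzyloxy)-4-[tri(propan-2-yl)silyloxy]phenyl}-2-hydroxyphenyl)-2-(triphenyl-λ5-phosphanylidene)ethan-1-one | O=C(C=P(c1ccccc1)(c1ccccc1)c1ccccc1)c1c(O)c(-c2c(OCc3ccccc3)cc(O[Si](C(C)C)(C(C)C)C(C)C)cc2OCc2ccccc2)c(OCc2ccccc2)cc1OCc1ccccc1 | intermediate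
15 | 4-(benzyloxy)benzoyl chloride | ClC(=O)c1ccc(OCc2ccccc2)cc1 | starting material
16 | 3,5-bis(benzyloxy)-6-{2,6-bis(benzyloxy)-4-[tri(propan-2-yl)silyloxy]phenyl}-2-[(triphenyl-λ5-phosphanylidene)acetyl]phenyl 4-(benzyloxy)benzoate | O=C(C=P(c1ccccc1)(c1ccccc1)c1ccccc1)c2c(OCc3ccccc3)cc(OCc3ccccc3)c(c2OC(=O)c4ccc(OCc5ccccc5)cc4)-c6c(OCc7ccccc7)cc(O[Si](C(C)C)(C(C)C)C(C)C)cc6OCc8ccccc8 | intermediate
17 | 5,7-bis(benzyloxy)-8-{2,6-bis(benzyloxy)-4-[tri(propan-2-yl)silyloxy]phenyl}-2-[4-(benzyloxy)phenyl]-4H-chromen-4-one | O=c1cc(-c2ccc(OCc3ccccc3)cc2)oc4c1c(OCc5ccccc5)cc(OCc5ccccc5)c4-c6c(OCc7ccccc7)cc(O[Si](C(C)C)(C(C)C)C(C)C)cc6OCc8ccccc8 | intermediate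
18 | 5,7-bis(benzyloxy)-8-[2,6-bis(benzyloxy)-4-hydroxyphenyl]-2-[4-(benzyloxy)phenyl]-4H-chromen-4-one | O=c1cc(-c2ccc(OCc3ccccc3)cc2)oc4c1c(OCc5ccccc5)cc(OCc5ccccc5)c4-c6c(OCc7ccccc7)cc(O)cc6OCc8ccccc8 | intermediate
19 | 3-(4-methoxyphenyl)prop-2-ynoic acid | COc1ccc(cc1)C#CC(O)=O | starting material
20 | ethyl 3-(4-methoxyphenyl)prop-2-ynoate | CCOC(=O)C#Cc1ccc(OC)cc1 | intermediate
21 | ethyl (2Z)-3-(3,5-bis(benzyloxy)-4-{5,7-bis(benzyloxy)-2-[4-(benzyloxy)phenyl]-4-oxo-4H-chromen-8-yl}phenoxy)-3-(4-methoxyphenyl)prop-2-enoate | CCOC(=O)/C=C(\Oc1cc(OCc2ccccc2)c(c(OCc2ccccc2)c1)-c1c(OCc2ccccc2)cc(OCc2ccccc2)c2c(=O)cc(oc12)-c1ccc(OCc2ccccc2)cc1)c1ccc(OC)cc1 | intermediate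
22 | (2Z)-3-(3,5-bis(benzyloxy)-4-{5,7-bis(benzyloxy)-2-[4-(benzyloxy)phenyl]-4-oxo-4H-chromen-8-yl}phenoxy)-3-(4-methoxyphenyl)prop-2-enoic acid | OC(=O)/C=C(\Oc1cc(OCc2ccccc2)c(c(OCc2ccccc2)c1)-c1c(OCc2ccccc2)cc(OCc2ccccc2)c2c(=O)cc(oc12)-c1ccc(OCc2ccccc2)cc1)c1ccc(OC)cc1 | intermediate
23 | 5,7-bis(benzyloxy)-6-{5,7-bis(benzyloxy)-2-[4-(benzyloxy)phenyl]-4-oxo-4H-chromen-8-yl}-2-(4-methoxyphenyl)-4H-chromen-4-one | COc1ccc(cc1)-c2cc(=O)c3c(OCc4ccccc4)c(c(OCc4ccccc4)cc3o2)-c5c(OCc6ccccc6)cc(OCc6ccccc6)c7c(=O)cc(oc57)-c8ccc(OCc9ccccc9)cc8 | intermediate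
24 | 5,7-dihydroxy-6-[5,7-dihydroxy-2-(4-hydroxyphenyl)-4-oxo-4H-chromen-8-yl]-2-(4-methoxyphenyl)-4H-chromen-4-one (CNP0302154.0) | COc1ccc(-c2cc(=O)c3c(O)c(-c4c(O)cc(O)c5c(=O)cc(-c6ccc(O)cc6)oc45)c(O)cc3o2)cc1 | target

Total step count: 16. Longest linear sequence: 13 steps (from 4 through steps 3 to 11 and 13 to 16).

Least certain steps

Step 10 (key step). The adduct of ylide carbon and ester carbonyl may collapse by expelling the phenoxide, so that the aroyl group moves from oxygen to the ylide carbon and an unreactive doubly stabilized ylide results. Alternatively, addition to the electron-rich, crowded 4-alkoxybenzoate may be so slow that long heating erodes the silyl ether. The fallback makes the acyl shift the productive path and sets out from 9. The dianion of 9 (LiN(SiMe3)2, 3 equiv, THF, −78 °C) is C-aroylated with 15 to give the 1,3-diketone 1-(4,6-bis(benzyloxy)-3-{2,6-bis(benzyloxy)-4-[tri(propan-2-yl)silyloxy]phenyl}-2-hydroxyphenyl)-3-[4-(benzyloxy)phenyl]propane-1,3-dione F1 (Baker–Venkataraman-type product). Cyclodehydration of F1 with catalytic TsOH in toluene at 80 °C closes O1–C2 through the only free phenol and comes back to the route at 17. With the 5-oxygen benzylated, no Wessely–Moser scrambling is possible in this acid step.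

Step 6. Protodeboronation of the di-ortho-alkoxy boronate may outrun transmetalation to the hindered arylpalladium intermediate; reduction of the iodide or α-arylation of the methyl ketone may also compete. The fallback replaces boron by zinc and sets out from 6 and 3. Bromine–lithium exchange on 6 (n-BuLi, THF, −78 °C) and transmetalation with ZnCl2 give {2,6-bis(benzyloxy)-4-[tri(propan-2-yl)silyloxy]phenyl}zinc chloride F2. F2 is used in excess in a Negishi coupling with 3 (Pd(OAc)2, SPhos, THF, 60 °C); the share protonated by the phenol returns as 5. The coupling comes back to the route at 9.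

Step 9. Acylation may occur at the ylide carbon, or the crowded, hydrogen-bonded phenol may react too slowly. The fallback puts the aroyl group on before phosphorus and sets out from 9. Acylation of 9 with 15 (Et3N, catalytic DMAP, CH2Cl2) gives 2-acetyl-3,5-bis(benzyloxy)-6-{2,6-bis(benzyloxy)-4-[tri(propan-2-yl)silyloxy]phenyl}phenyl 4-(benzyloxy)benzoate F3. Soft enolization (Me3SiOTf, Et3N, CH2Cl2, 0 °C), which forms no free enolate and so avoids an acyl shift, gives the trimethylsilyl enol ether F4. NBS in THF at −78 °C converts F4 to the bromoacetyl ester F5. PPh3 in toluene gives the phosphonium bromide F6, and aqueous NaHCO3 deprotonates F6 to come back to the route at 16.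

Step 4. Bromine may enter next to the silyloxy group, or a second bromination may follow, if the steric bias of the silyl group is weaker than assumed. The fallback replaces electrophilic substitution by directed ortho-lithiation and sets out from 5. The proton between the two benzyloxy groups is the most acidic ring proton (n-BuLi, THF, 0 °C), which gives 7 directly; the borate quench then comes back to the route at 8. The risk of this fallback is benzylic deprotonation.

Step 16. Cleavage of the hindered benzyl ethers next to the biaryl axis may be slow, so that reduction of a C2=C3 bond to the flavanone level begins before debenzylation is complete. The fallback replaces hydrogenolysis by Lewis-acid cleavage with a cation scavenger and sets out from 23: BCl3 and pentamethylbenzene in CH2Cl2 at −78 °C should remove the benzyl groups and leave the non-chelated aryl methyl ether and the double bonds. It comes back to the route at 24.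

Further compounds

F1 | step 10 | 1-(4,6-bis(benzyloxy)-3-{2,6-bis(benzyloxy)-4-[tri(propan-2-yl)silyloxy]phenyl}-2-hydroxyphenyl)-3-[4-(benzyloxy)phenyl]propane-1,3-dione | O=C(CC(=O)c1ccc(OCc2ccccc2)cc1)c1c(O)c(-c2c(OCc3ccccc3)cc(O[Si](C(C)C)(C(C)C)C(C)C)cc2OCc2ccccc2)c(OCc2ccccc2)cc1OCc1ccccc1
F2 | step 6 | {2,6-bis(benzyloxy)-4-[tri(propan-2-yl)silyloxy]phenyl}zinc chloride | Cl[Zn]c1c(OCc2ccccc2)cc(O[Si](C(C)C)(C(C)C)C(C)C)cc1OCc1ccccc1
F3 | step 9 | 2-acetyl-3,5-bis(benzyloxy)-6-{2,6-bis(benzyloxy)-4-[tri(propan-2-yl)silyloxy]phenyl}phenyl 4-(benzyloxy)benzoate | CC(=O)c1c(OCc2ccccc2)cc(OCc2ccccc2)c(c1OC(=O)c1ccc(OCc2ccccc2)cc1)-c1c(OCc2ccccc2)cc(O[Si](C(C)C)(C(C)C)C(C)C)cc1OCc1ccccc1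
F4 | step 9 | 3,5-bis(benzyloxy)-6-{2,6-bis(benzyloxy)-4-[tri(propan-2-yl)silyloxy]phenyl}-2-[1-(trimethylsilyloxy)ethenyl]phenyl 4-(benzyloxy)benzoate | C=C(O[Si](C)(C)C)c1c(OCc2ccccc2)cc(OCc2ccccc2)c(c1OC(=O)c1ccc(OCc2ccccc2)cc1)-c1c(OCc2ccccc2)cc(O[Si](C(C)C)(C(C)C)C(C)C)cc1OCc1ccccc1
F5 | step 9 | 3,5-bis(benzyloxy)-6-{2,6-bis(benzyloxy)-4-[tri(propan-2-yl)silyloxy]phenyl}-2-(bromoacetyl)phenyl 4-(benzyloxy)benzoate | O=C(CBr)c1c(OCc2ccccc2)cc(OCc2ccccc2)c(c1OC(=O)c1ccc(OCc2ccccc2)cc1)-c1c(OCc2ccccc2)cc(O[Si](C(C)C)(C(C)C)C(C)C)cc1OCc1ccccc1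
F6 | step 9 | {2-[2-{[4-(benzyloxy)benzoyl]oxy}-4,6-bis(benzyloxy)-3-{2,6-bis(benzyloxy)-4-[tri(propan-2-yl)silyloxy]phenyl}phenyl]-2-oxoethyl}triphenylphosphonium bromide | [Br-].O=C(C[P+](c1ccccc1)(c1ccccc1)c1ccccc1)c1c(OCc2ccccc2)cc(OCc2ccccc2)c(c1OC(=O)c1ccc(OCc2ccccc2)cc1)-c1c(OCc2ccccc2)cc(O[Si](C(C)C)(C(C)C)C(C)C)cc1OCc1ccccc1
F0 | step 4 | none | none
F0 | step 16 | none | none
A1 | alternative 1 | 5,7-dihydroxy-8-[7-hydroxy-2-(4-hydroxyphenyl)-5-methoxy-4-oxo-4H-chromen-8-yl]-2-(4-methoxyphenyl)-4H-chromen-4-one | COc1ccc(cc1)-c1cc(=O)c2c(O)cc(O)c(c2o1)-c1c(O)cc(OC)c2c(=O)cc(oc12)-c1ccc(O)cc1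
A2 | alternative 1 | 5,7-dihydroxy-6-[7-hydroxy-2-(4-hydroxyphenyl)-5-methoxy-4-oxo-4H-chromen-8-yl]-2-(4-methoxyphenyl)-4H-chromen-4-one | COc1ccc(cc1)-c2cc(=O)c3c(O)c(c(O)cc3o2)-c4c(O)cc(OC)c5c(=O)cc(oc45)-c6ccc(O)cc6
A3 | alternative 2 | 5,7-bis(benzyloxy)-6-{5,7-bis(benzyloxy)-2-[4-(benzyloxy)phenyl]-4-oxo-4H-chromen-8-yl}-2-(4-methoxyphenyl)-4H-chromen-4-one (identical with 23) | COc1ccc(cc1)-c2cc(=O)c3c(OCc4ccccc4)c(c(OCc4ccccc4)cc3o2)-c5c(OCc6ccccc6)cc(OCc6ccccc6)c7c(=O)cc(oc57)-c8ccc(OCc9ccccc9)cc8
A4 | alternative 3 | methyl 6-[4-(benzyloxy)phenyl]-2-(1-{2,6-bis(benzyloxy)-4-[tri(propan-2-yl)silyloxy]phenyl}-2-oxopropyl)-4-oxo-4H-pyran-3-carboxylate (racemic) | COC(=O)c1c(C(C(C)=O)c2c(OCc3ccccc3)cc(O[Si](C(C)C)(C(C)C)C(C)C)cc2OCc2ccccc2)oc(-c2ccc(OCc3ccccc3)cc2)cc1=O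
A5 | alternative 3 | 8-{2,6-bis(benzyloxy)-4-[tri(propan-2-yl)silyloxy]phenyl}-2-[4-(benzyloxy)phenyl]-5,7-dihydroxy-4H-chromen-4-one | Oc1cc(O)c(c2oc(cc(=O)c12)-c3ccc(OCc4ccccc4)cc3)-c5c(OCc6ccccc6)cc(O[Si](C(C)C)(C(C)C)C(C)C)cc5OCc7ccccc7
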